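**Retrosynthetic overview**
1. Labels: ring A is the formyl-bearing benzene ring, with primed locants (C1′ CH3, C2′ H, C3′ OH, C4′ CHO, C5′ ether O, C6′ lactone C=O); ring B is the benzene ring of the chroman-4-one (C5 CH3, C6 ester O, C7 ether O, C8 OH); ring C is the seven-membered lactone; ring D is the dihydropyranone.
2. Feature used: the adjacent ring A carbons C5′ and C6′ carry the diaryl ether oxygen and the lactone carbonyl carbon, like the two ends of an aryne. Cutting C5′–O and C6′–C(=O) together gives a 3-chloroaryne (from silyl triflate 6), the C7 phenoxide of chromanone 14 and CO2.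
3. After the coupling: ring C by lactonisation of the C6′ carboxyl onto the C6 oxygen, exchange of the steering chlorine at C1′ for methyl (Negishi), BCl3 deprotection, formylation at C4′ last.
4. Ring B: the acetyl hydroquinone from 2,3-dimethoxy-5-methylbenzoquinone is annulated to ring D by Kabbe condensation with acetone; this is preferred to a direct Friedel–Crafts reaction with 3-methylbut-2-enoic acid, which can alkylate the ring to a dihydrocoumarin. The C6 oxygen is then masked as MOM ether and the 7-methoxy, para to the ketone, is cleaved selectively.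
5. Order of ring formation: ring D (step 6), then ring C (step 11); rings A and B come from purchased arenes.

Key step: step 9

Remark: the target has no stereocentre, so no step has to set or preserve configuration.

**Step 1**
Reactants: 1 4-(benzyloxy)phenol
Product: 2 4-(benzyloxy)-2-chlorophenol
Conditions: SO2Cl2 (1.05 equiv), i-Bu2NH (cat.), toluene, 0 °C → rt
Reagents that add atoms: sulfuryl chloride, O=S(=O)(Cl)Cl
Why: Amine-catalysed electrophilic chlorination of a phenol goes ortho to the hydroxyl, since the para position is blocked by the benzyloxy group and the hydroxyl is the stronger director.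

**Step 2**
Reactants: 2 4-(benzyloxy)-2-chlorophenol
Product: 3 4-(benzyloxy)-2-bromo-6-chlorophenol
Conditions: NBS (1.0 equiv), i-Pr2NH (cat.), CH2Cl2, 0 °C
Reagents that add atoms: N-bromosuccinimide, O=C1CCC(=O)N1Br
Why: Electrophilic ortho-bromination of a phenol with NBS and a secondary amine should take the one remaining position ortho to the hydroxyl.

**Step 3**
Reactants: 3 4-(benzyloxy)-2-bromo-6-chlorophenol
Product: 6 4-(benzyloxy)-2-chloro-6-(trimethylsilyl)phenyl trifluoromethanesulfonate, via aryl trimethylsilyl ether 4 (not isolated), via lithium 2-silylphenoxide 5 (not isolated)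
Conditions: HMDS, THF, 65 °C, then evaporation; n-BuLi (1.05 equiv), THF, −78 °C; Tf2O, −78 °C → rt
Reagents that add atoms: hexamethyldisilazane, C[Si](C)(C)N[Si](C)(C)C; trifluoromethanesulfonic anhydride, O=S(=O)(OS(=O)(=O)C(F)(F)F)C(F)(F)F
Why: This is the standard route to ortho-silylaryl triflates: bromine–lithium exchange (much faster than chlorine exchange) on the O-silyl bromophenol triggers the 1,3 retro-Brook shift of silicon from oxygen to carbon, and the phenoxide is then triflated.

**Step 4**
Reactants: 7 2,3-dimethoxy-5-methyl-1,4-benzoquinone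
Product: 8 2,3-dimethoxy-5-methylbenzene-1,4-diol
Conditions: Na2S2O4, EtOAc/H2O, rt, argon
Reagents that add atoms: none
Why: Dithionite reduction of a benzoquinone to its hydroquinone is general and leaves the methoxy groups untouched.

**Step 5**
Reactants: 8 2,3-dimethoxy-5-methylbenzene-1,4-diol
Product: 9 1-(2,5-dihydroxy-3,4-dimethoxy-6-methylphenyl)ethan-1-one
Conditions: AcOH (3 equiv), BF3·OEt2, 90 °C, argon; then H2O
Reagents that add atoms: acetic acid, CC(=O)O
Why: BF3-mediated Friedel–Crafts (Nencki-type) C-acylation of the electron-rich hydroquinone can only take the single free ring position and should stop at the ortho-hydroxy ketone, which is held as a boron chelate until work-up.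

**Step 6**
Reactants: 9 1-(2,5-dihydroxy-3,4-dimethoxy-6-methylphenyl)ethan-1-one
Product: 11 6-hydroxy-7,8-dimethoxy-2,2,5-trimethylchroman-4-one, via ortho-hydroxyaryl enone 10 (not isolated)
Conditions: acetone (5 equiv), pyrrolidine (0.5 equiv), EtOH, 70 °C (sealed), argon
Reagents that add atoms: acetone, CC(C)=O
Why: Kabbe chromanone synthesis: pyrrolidine mediates the aldol condensation of the methyl ketone with acetone to enone 10, and the ortho phenol closes ring D by 6-endo oxa-Michael addition; C2 carries two methyl groups, so no stereocentre arises.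

**Step 7**
Reactants: 11 6-hydroxy-7,8-dimethoxy-2,2,5-trimethylchroman-4-one
Product: 12 7,8-dimethoxy-6-(methoxymethoxy)-2,2,5-trimethylchroman-4-one
Conditions: MOMCl (1.5 equiv), i-Pr2NEt (2 equiv), CH2Cl2, 0 → 40 °C
Reagents that add atoms: chloromethyl methyl ether, COCCl
Why: Williamson-type O-alkylation of the only free phenol gives an acetal that can later be removed with acid without touching the methyl or benzyl ethers.

**Step 8**
Reactants: 12 7,8-dimethoxy-6-(methoxymethoxy)-2,2,5-trimethylchroman-4-one
Product: 14 7-hydroxy-8-methoxy-6-(methoxymethoxy)-2,2,5-trimethylchroman-4-one, via sodium phenoxide 13 (not isolated)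
Conditions: NaSEt (3 equiv), DMF, 100 °C; then cold 1 M HCl to pH 4
Reagents that add atoms: none
Why: Thiolate SN2 demethylation of aryl methyl ethers is fastest where the leaving phenoxide is best stabilised, here at the 7-methoxy para to the C4 ketone, and the phenoxide formed should protect the ring from a second cleavage.

**Step 9**
Reactants: 6 4-(benzyloxy)-2-chloro-6-(trimethylsilyl)phenyl trifluoromethanesulfonate; 14 7-hydroxy-8-methoxy-6-(methoxymethoxy)-2,2,5-trimethylchroman-4-one; 15 carbon dioxide
Product: 20 4-(benzyloxy)-2-chloro-6-{[8-methoxy-6-(methoxymethoxy)-2,2,5-trimethyl-4-oxochroman-7-yl]oxy}benzoic acid, via potassium phenoxide 16 (not isolated), via aryne 17 (not isolated), via aryl potassium adduct 18 (not isolated), via potassium carboxylate 19 (not isolated)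
Conditions: 14, KH (1.0 equiv), THF, 0 °C; then 18-crown-6 (3 equiv), KF (3 equiv), CO2 (1 atm), slow addition of 6 (1.2 equiv), THF, 0 °C → rt; cold 1 M HCl work-up
Reagents that add atoms: none
Why: Proposed new method: fluoride attacks the silicon of 6 and triflate leaves to give aryne 17, phenoxide 16 adds to the aryne carbon remote from chlorine, and the ortho-chloroaryl anion 18 is carboxylated by CO2, so the C5′–O ether bond and the C6′–carboxyl C–C bond form on adjacent ring A carbons in one operation. The closest known reaction types are the three-component coupling of arynes with amines and CO2 to anthranilic acids and the fluoride-mediated O-arylation of phenols by arynes; a phenoxide has not been shown as the nucleophile in the carboxylative version. No ring is closed and no stereocentre is formed. The step needs regioselective addition to the aryne: the inductively withdrawing chlorine next to the triple bond polarises it and stabilises the anion at the neighbouring carbon, so oxygen should go to the far carbon, and the benzyloxy group para to the anion carbon opposes this only weakly. It also needs carboxylation to outrun protonation and chloride loss, which is why the phenoxide is pre-formed with KH (only H2 leaves, no proton donor remains) and CO2 is kept in excess during slow addition of 6. The fully substituted ring B offers no carbon site, so only O-arylation is possible.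

**Step 10**
Reactants: 20 4-(benzyloxy)-2-chloro-6-{[8-methoxy-6-(methoxymethoxy)-2,2,5-trimethyl-4-oxochroman-7-yl]oxy}benzoic acid
Product: 21 4-(benzyloxy)-2-chloro-6-[(6-hydroxy-8-methoxy-2,2,5-trimethyl-4-oxochroman-7-yl)oxy]benzoic acid
Conditions: 3 M HCl, MeOH/THF, 45 °C
Reagents that add atoms: none
Why: Acid-catalysed transacetalisation of the MOM ether to methanol should free the C6 phenol, while the di-ortho-substituted benzoic acid is too hindered for Fischer esterification and the benzyl and methyl ethers are stable.

**Step 11**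
Reactants: 21 4-(benzyloxy)-2-chloro-6-[(6-hydroxy-8-methoxy-2,2,5-trimethyl-4-oxochroman-7-yl)oxy]benzoic acid
Product: 22 C1′-chloro-C3′-benzyloxy-8-methoxy depsidone (lactone C6′–C(=O)–O–C6 and ether C5′–O–C7 on the 2,2,5-trimethylchroman-4-one)
Conditions: DCC (1.3 equiv), DMAP (0.1 equiv), CH2Cl2 (0.01 M), rt
Reagents that add atoms: none
Why: Carbodiimide (Steglich-type) lactonisation: the activated ring A carboxyl is captured intramolecularly by the C6 phenol, closing the seven-membered ring C by 7-exo-trig acyl substitution, the usual closure of depsidones from 2-(2-hydroxyaryloxy)benzoic acids.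

**Step 12**
Reactants: 22 C1′-chloro-C3′-benzyloxy-8-methoxy depsidone
Product: 23 C1′-methyl-C3′-benzyloxy-8-methoxy depsidone
Conditions: MeZnCl (2 equiv), Pd2(dba)3 (2.5 mol %), XPhos (10 mol %), THF, 60 °C
Reagents that add atoms: methylzinc chloride, C[Zn]Cl
Why: Negishi cross-coupling: zerovalent palladium with the bulky biarylphosphine inserts into the aryl chloride ortho to the lactone carbonyl, and methylzinc chloride transfers methyl under neutral conditions that should spare the aryl ester, the ketone and the ethers.

**Step 13**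
Reactants: 23 C1′-methyl-C3′-benzyloxy-8-methoxy depsidone
Product: 24 C1′-methyl-C3′-hydroxy-8-hydroxy depsidone (the target without its C4′ formyl group)
Conditions: BCl3 (6 equiv), C6HMe5 (3 equiv), CH2Cl2, −78 °C → rt; then H2O
Reagents that add atoms: none
Why: BCl3 cleaves the benzyl ether at low temperature (pentamethylbenzene traps the benzyl cation) and on warming should cleave the C8 methyl ether, the crowded central ether of a 1,2,3-trioxygenated arene and so of the type that BCl3 demethylates, while the aryl lactone and the chromanone have no comparably labile C–O bond.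

**Step 14**
Reactants: 24 C1′-methyl-C3′-hydroxy-8-hydroxy depsidone
Product: 26 target CNP0271978.0 (C1′-methyl-C3′-hydroxy-C4′-formyl-8-hydroxy depsidone), via aryl(chloro)methyl methyl ether 25 (not isolated)
Conditions: TiCl4 (4 equiv), Cl2CHOMe (1.5 equiv), CH2Cl2, 0 °C → rt; then 1 M HCl
Reagents that add atoms: dichloromethyl methyl ether, COC(Cl)Cl; water, O
Why: Rieche formylation: the ring A phenol, bound as ArOTiCl3, directs the electrophile to an ortho position, and C4′, between the hydroxyl and the diaryl ether oxygen, is expected to react, while ring B has no free position; the regiochemistry is the main uncertainty of this step.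

**Compound list**
1 | 4-(benzyloxy)phenol | Oc1ccc(OCc2ccccc2)cc1 | starting material
2 | 4-(benzyloxy)-2-chlorophenol | Oc1ccc(OCc2ccccc2)cc1Cl | intermediate
3 | 4-(benzyloxy)-2-bromo-6-chlorophenol | Oc1c(Br)cc(OCc2ccccc2)cc1Cl | intermediate
4 | [4-(benzyloxy)-2-bromo-6-chlorophenoxy]trimethylsilane | C[Si](C)(C)Oc1c(Br)cc(OCc2ccccc2)cc1Cl | intermediate
5 | lithium 4-(benzyloxy)-2-chloro-6-(trimethylsilyl)phenoxide | [Li+].[O-]c1c(Cl)cc(OCc2ccccc2)cc1[Si](C)(C)C | intermediate
6 | 4-(benzyloxy)-2-chloro-6-(trimethylsilyl)phenyl trifluoromethanesulfonate | C[Si](C)(C)c1cc(OCc2ccccc2)cc(Cl)c1OS(=O)(=O)C(F)(F)F | intermediate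
7 | 2,3-dimethoxy-5-methyl-1,4-benzoquinone | COC1=C(OC)C(=O)C(C)=CC1=O | starting material
8 | 2,3-dimethoxy-5-methylbenzene-1,4-diol | Oc1cc(C)c(O)c(OC)c1OC | intermediate
9 | 1-(2,5-dihydroxy-3,4-dimethoxy-6-methylphenyl)ethan-1-one | CC(=O)c1c(C)c(O)c(OC)c(OC)c1O | intermediate
10 | 1-(2,5-dihydroxy-3,4-dimethoxy-6-methylphenyl)-3-methylbut-2-en-1-one | CC(C)=CC(=O)c1c(C)c(O)c(OC)c(OC)c1O | intermediate
11 | 6-hydroxy-7,8-dimethoxy-2,2,5-trimethylchroman-4-one | Cc1c(O)c(OC)c(OC)c2OC(C)(C)CC(=O)c12 | intermediate
12 | 7,8-dimethoxy-6-(methoxymethoxy)-2,2,5-trimethylchroman-4-one | Cc1c(OCOC)c(OC)c(OC)c2OC(C)(C)CC(=O)c12 | intermediate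
13 | sodium 8-methoxy-6-(methoxymethoxy)-2,2,5-trimethyl-4-oxochroman-7-olate | [Na+].[O-]c1c(OC)c2OC(C)(C)CC(=O)c2c(C)c1OCOC | intermediate
14 | 7-hydroxy-8-methoxy-6-(methoxymethoxy)-2,2,5-trimethylchroman-4-one | Cc1c(OCOC)c(O)c(OC)c2OC(C)(C)CC(=O)c12 | intermediate
15 | carbon dioxide | O=C=O | starting material
16 | potassium 8-methoxy-6-(methoxymethoxy)-2,2,5-trimethyl-4-oxochroman-7-olate | [K+].[O-]c1c(OC)c2OC(C)(C)CC(=O)c2c(C)c1OCOC | intermediate
17 | 5-(benzyloxy)-3-chloro-1,2-didehydrobenzene (aryne) | ClC1=CC(OCc2ccccc2)=CC#C1 | intermediate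
18 | 2-aryloxy-4-(benzyloxy)-6-chlorophenylpotassium (aryl = the chroman-7-yl group of 14) | [K]c1c(Cl)cc(OCc2ccccc2)cc1Oc1c(OC)c2OC(C)(C)CC(=O)c2c(C)c1OCOC | intermediate
19 | potassium salt of acid 20 | [K+].[O-]C(=O)c1c(Cl)cc(OCc2ccccc2)cc1Oc1c(OC)c2OC(C)(C)CC(=O)c2c(C)c1OCOC | intermediate
20 | 4-(benzyloxy)-2-chloro-6-{[8-methoxy-6-(methoxymethoxy)-2,2,5-trimethyl-4-oxochroman-7-yl]oxy}benzoic acid | OC(=O)c1c(Cl)cc(OCc2ccccc2)cc1Oc1c(OC)c2OC(C)(C)CC(=O)c2c(C)c1OCOC | intermediate
21 | 4-(benzyloxy)-2-chloro-6-[(6-hydroxy-8-methoxy-2,2,5-trimethyl-4-oxochroman-7-yl)oxy]benzoic acid | OC(=O)c1c(Cl)cc(OCc2ccccc2)cc1Oc1c(OC)c2OC(C)(C)CC(=O)c2c(C)c1O | intermediate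
22 | C1′-chloro-C3′-benzyloxy-8-methoxy depsidone (lactone C6′–C(=O)–O–C6, ether C5′–O–C7, fused 2,2,5-trimethylchroman-4-one) | Clc1cc(OCc2ccccc2)cc2c1C(=O)Oc1c(C)c3c(c(OC)c1O2)OC(C)(C)CC3=O | intermediate
23 | C1′-methyl-C3′-benzyloxy-8-methoxy depsidone | Cc1cc(OCc2ccccc2)cc2c1C(=O)Oc1c(C)c3c(c(OC)c1O2)OC(C)(C)CC3=O | intermediate
24 | C1′-methyl-C3′-hydroxy-8-hydroxy depsidone (target without its C4′ formyl group) | Cc1cc(O)cc2c1C(=O)Oc1c(C)c3c(c(O)c1O2)OC(C)(C)CC3=O | intermediate
25 | C4′-[chloro(methoxy)methyl] derivative of 24 (racemic, hydrolysed on work-up) | Cc1cc(O)c(C(Cl)OC)c2c1C(=O)Oc1c(C)c3c(c(O)c1O2)OC(C)(C)CC3=O | intermediate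
26 | CNP0271978.0 (C1′-methyl-C3′-hydroxy-C4′-formyl-8-hydroxy depsidone fused to the 2,2-dimethylchroman-4-one) | Cc1cc(O)c(C=O)c2c1C(=O)Oc1c(C)c3c(c(O)c1O2)OC(C)(C)CC3=O | target

**Step count and risks**
Total step count: 14. Longest linear sequence: 11 steps (steps 4–14, from 7 to 26).

Steps most likely to fail:

1. Step 9 (three-component coupling). The ortho-chloroaryl anion may be protonated before it meets CO2, by adventitious proton donors or by the α-methylene of the chromanone. It may also lose chloride to a second aryne, and the phenoxide may attack the triflate sulfur instead of waiting for the aryne. The fallback uses known chemistry, sets out from 14 and returns at 20. Commercial 2,6-dichloro-4-hydroxybenzaldehyde F1 is O-benzylated (BnBr, K2CO3, DMF) to 4-(benzyloxy)-2,6-dichlorobenzaldehyde F2. Pinnick oxidation (NaClO2, NaH2PO4, 2-methyl-2-butene, t-BuOH/H2O) then gives 4-(benzyloxy)-2,6-dichlorobenzoic acid F3. Ullmann ether synthesis of 14 with F3 (Cu powder, Cu2O, K2CO3, DMF, 120 °C) is assisted by the ortho-carboxylate, and because the two chlorines are equivalent, mono-substitution should give acid 20 without a regiochemical question.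

2. Step 8 (selective demethylation). The basic thiolate may open ring D by β-elimination of the ring oxygen from the ketone enolate, followed by thiol conjugate addition, or may attack the MOM methylene or the 8-methoxy group. The fallback sets out from 11 and returns at 14. BCl3 (2 equiv, CH2Cl2, −78 → −20 °C) is bound by the free 6-hydroxyl and should cleave the adjacent 7-methoxy, which is also the one para to the ketone, to give 6,7-dihydroxy-8-methoxy-2,2,5-trimethylchroman-4-one F4. Allyl bromide (1.0 equiv) with KHCO3 in DMF at rt should alkylate the more acidic 7-hydroxyl to give 7-(allyloxy)-6-hydroxy-8-methoxy-2,2,5-trimethylchroman-4-one F5. MOMCl with i-Pr2NEt then gives 7-(allyloxy)-8-methoxy-6-(methoxymethoxy)-2,2,5-trimethylchroman-4-one F6, and Tsuji–Trost deallylation (Pd(PPh3)4, morpholine, THF, rt) returns 14.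

3. Step 14 (formylation). The electrophile may enter at C2′, between the hydroxyl and the methyl group and para to the ether oxygen, instead of C4′, or may enter twice. The fallback sets out from 22 and ends at 26; it formylates while chlorine is still on ring A. BCl3 with C6HMe5 on 22 gives the C1′-chloro-C3′-hydroxy-8-hydroxy depsidone F7. Rieche formylation (TiCl4, Cl2CHOMe) of F7 should give the C1′-chloro-C3′-hydroxy-C4′-formyl-8-hydroxy depsidone F8, because chlorine deactivates its ortho position C2′ inductively while C4′ is para to chlorine and ortho to both oxygens. The chloride, now activated by the para formyl group and the ortho lactone carbonyl, is methylated last by Stille coupling (SnMe4, Pd(P(t-Bu)3)2, CsF, dioxane, 100 °C), which should tolerate the free phenols and the aldehyde, to give 26.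

**Further compounds**
F1 | step 9 | 2,6-dichloro-4-hydroxybenzaldehyde | O=Cc1c(Cl)cc(O)cc1Cl
F2 | step 9 | 4-(benzyloxy)-2,6-dichlorobenzaldehyde | O=Cc1c(Cl)cc(OCc2ccccc2)cc1Cl
F3 | step 9 | 4-(benzyloxy)-2,6-dichlorobenzoic acid | OC(=O)c1c(Cl)cc(OCc2ccccc2)cc1Cl
F4 | step 8 | 6,7-dihydroxy-8-methoxy-2,2,5-trimethylchroman-4-one | Cc1c(O)c(O)c(OC)c2OC(C)(C)CC(=O)c12
F5 | step 8 | 7-(allyloxy)-6-hydroxy-8-methoxy-2,2,5-trimethylchroman-4-one | Cc1c(O)c(OCC=C)c(OC)c2OC(C)(C)CC(=O)c12
F6 | step 8 | 7-(allyloxy)-8-methoxy-6-(methoxymethoxy)-2,2,5-trimethylchroman-4-one | Cc1c(OCOC)c(OCC=C)c(OC)c2OC(C)(C)CC(=O)c12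
F7 | step 14 | C1′-chloro-C3′-hydroxy-8-hydroxy depsidone | Clc1cc(O)cc2c1C(=O)Oc1c(C)c3c(c(O)c1O2)OC(C)(C)CC3=O
F8 | step 14 | C1′-chloro-C3′-hydroxy-C4′-formyl-8-hydroxy depsidone | Clc1cc(O)c(C=O)c2c1C(=O)Oc1c(C)c3c(c(O)c1O2)OC(C)(C)CC3=O
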